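**Retrosynthetic overview**
1. The target comes from global debenzylation of 43, which is made by a Heck union of the left-half aryl chloride 31 (ring C) with the right-half 4-vinyl-dihydrobenzofuran 42 (E-stilbene).
2. Both trans-dihydrofurans come from [4+1] annulation of an o-quinone methide with a 4-(benzyloxy)benzyl sulfonium ylide: on the C5/C6–O edge of the seven-membered-ring core (substrate control) and on a simple phenol for 42 (chiral sulfide control).
3. Ring C is put on C10 by decarboxylative nickel arylation, and C10 is then inverted through the lateral enolate, because the target has ring C cis to the C11 aryl group (10S,11S) while the arylation should deliver trans.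
4. The seven-membered ring comes from σ-insertion of 3,5-bis(benzyloxy)benzyne into the C1–C2 bond of indanone ketoester 5; the feature that calls for this is that ring B carries the C5 methine and the C10 methine on adjacent carbons (C5a, C9a) with the furan oxygen on C6 next to C5a, the 1,2,3-pattern that a 3-alkoxyaryne leaves.
5. Ring order: ring A with the five-membered ring (enantioselective Nazarov, sets C11), then ring B with expansion to the seven-membered ring, then ring C, then the left dihydrofuran; the right dihydrofuran is made separately; then union.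

Key step: step 7

Remark: all phenols are carried as benzyl ethers (cleaved last with BCl3/pentamethylbenzene) because Lewis-acid demethylation would endanger the stilbene, the two trans-dihydrofurans and C11; in step 3 whichever enantiomer of the chiral ligand delivers the drawn product is taken; the sense of induction written for the chiral sulfide (step 23) is assigned by analogy with its model reactions, and the antipode is used if it proves opposite.
Locants C1–C11 are those of the dibenzo[a,d][7]annulene core; C12 is the left furan CH that bears the aryl group.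

**Route**

Step 1
Reactants: 1 methyl 3,5-bis(benzyloxy)benzoate
Product: 2 methyl 3-[3,5-bis(benzyloxy)phenyl]-3-oxopropanoate
Conditions: MeOAc, LiN(SiMe3)2 (2.5 equiv), THF, −78 → 0 °C; aq. HCl
Reagents that add atoms: methyl acetate, CC(=O)OC
Why: Crossed Claisen condensation in which the lithium enolate of methyl acetate acylates the non-enolisable aryl ester and the excess base removes the acidic product as its enolate, which drives the reaction.

Step 2
Reactants: 2 methyl 3-[3,5-bis(benzyloxy)phenyl]-3-oxopropanoate; 3 4-(benzyloxy)benzaldehyde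
Product: 4 methyl 2-[3,5-bis(benzyloxy)benzoyl]-3-[4-(benzyloxy)phenyl]prop-2-enoate (E/Z mixture)
Conditions: piperidine (cat.), AcOH (cat.), toluene, reflux, azeotropic removal of water
Reagents that add atoms: none
Why: Knoevenagel condensation of the active methylene with a non-enolisable aldehyde; the alkene geometry is irrelevant because both isomers converge in step 3.

Step 3
Reactants: 4 methyl 2-[3,5-bis(benzyloxy)benzoyl]-3-[4-(benzyloxy)phenyl]prop-2-enoate
Product: 5 methyl (2R,3S)-4,6-bis(benzyloxy)-3-[4-(benzyloxy)phenyl]-1-oxo-2,3-dihydro-1H-indene-2-carboxylate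
Conditions: Cu(OTf)2 (10 mol %), chiral Ph-box (11 mol %, the enantiomer that gives the 3S product), CH2Cl2, 4 Å molecular sieves, rt
Reagents that add atoms: none
Why: Enantioselective Nazarov cyclisation in which the chiral divalent copper bis(oxazoline) complex chelates the two carbonyls, the electron-rich aryl ring closes at its ortho carbon (para to one benzyloxy group) onto the arylidene carbon in a conrotatory 4π-electrocyclisation whose torquoselectivity is set by the ligand and fixes C3 as S, and C2 then equilibrates through the enol to the trans (2R) ester.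

Step 4
Reactants: 6 3,5-bis(benzyloxy)phenol
Product: 7 3,5-bis(benzyloxy)-2-bromophenol
Conditions: NBS, i-Pr2NH (10 mol %), CH2Cl2, −78 → 0 °C
Reagents that add atoms: N-bromosuccinimide, O=C1CCC(=O)N1Br
Why: Amine-catalysed bromination with NBS is ortho-selective for phenols, so bromine should enter C2 (between OH and one benzyloxy group, para to the other) rather than C4.

Step 5
Reactants: 7 3,5-bis(benzyloxy)-2-bromophenol
Product: 8 [3,5-bis(benzyloxy)-2-bromophenoxy]trimethylsilane
Conditions: (Me3Si)2NH, THF, 70 °C; concentrate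
Reagents that add atoms: hexamethyldisilazane, C[Si](C)(C)N[Si](C)(C)C
Why: O-Silylation of the phenol, driven by loss of ammonia, sets up the oxygen-to-carbon silyl shift.

Step 6
Reactants: 8 [3,5-bis(benzyloxy)-2-bromophenoxy]trimethylsilane
Product: 11 3,5-bis(benzyloxy)-2-(trimethylsilyl)phenyl trifluoromethanesulfonate, via aryllithium 9 (not isolated), via lithium phenolate 10 (not isolated)
Conditions: n-BuLi, THF, −100 → −78 °C; Tf2O, −100 °C → rt
Reagents that add atoms: trifluoromethanesulfonic anhydride, O=S(=O)(OS(=O)(=O)C(F)(F)F)C(F)(F)F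
Why: Bromine–lithium exchange gives aryllithium 9, which undergoes the anionic 1,3 O→C silyl shift (retro-Brook rearrangement) to phenolate 10, and this is trapped as the triflate.

Step 7
Reactants: 5 methyl (2R,3S)-4,6-bis(benzyloxy)-3-[4-(benzyloxy)phenyl]-1-oxo-2,3-dihydro-1H-indene-2-carboxylate; 11 3,5-bis(benzyloxy)-2-(trimethylsilyl)phenyl trifluoromethanesulfonate
Product: 14 methyl (10R,11S)-1,3,6,8-tetrakis(benzyloxy)-11-[4-(benzyloxy)phenyl]-5-oxo-10,11-dihydro-5H-dibenzo[a,d][7]annulene-10-carboxylate, via aryne 12 (not isolated), via benzocyclobutenoxide 13 (not isolated)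
Conditions: 11 (1.5 equiv), CsF (3.5 equiv), MeCN, 80 °C
Reagents that add atoms: none
Why: Fluoride removes the silyl group of 11 and triflate leaves to give aryne 12, while CsF in MeCN forms the cesium enolate of 5, whose carbon (indanone C2) adds to the aryne carbon remote from the flanking benzyloxy group so that the aryl anion develops ortho to that oxygen, where it is inductively stabilised. This anion closes onto the indanone carbonyl (4-exo-trig) to give benzocyclobutenoxide 13, and retro-aldol (Grob-type) fragmentation of the old C1–C2 bond, driven by strain release and by formation of an ester-stabilised benzylic anion, opens it, so the seven-membered ring is closed by a two-carbon ring expansion of the five-membered ring and not by a direct cyclisation. The closest known reaction type is the aryne acyl-alkylation (C–C σ-insertion) of cyclic β-ketoesters, which gives benzannulated rings two atoms larger. No stereocentre of the target is created here: C11 (from step 3) is not touched, and C10 is an epimerisable ester α-carbon that should settle as the trans ester and is replaced in step 11. The step needs regioselectivity on the unsymmetrical aryne, which the benzyloxy group next to the triple bond secures (the acyl carbon ends ortho to oxygen, giving C5a–C6–O and C9a–C10), and insertion in preference to simple α-arylation, which the strained five-membered ketoester favours.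

Step 8
Reactants: 14 methyl (10R,11S)-1,3,6,8-tetrakis(benzyloxy)-11-[4-(benzyloxy)phenyl]-5-oxo-10,11-dihydro-5H-dibenzo[a,d][7]annulene-10-carboxylate
Product: 15 (10R,11S)-1,3,6,8-tetrakis(benzyloxy)-11-[4-(benzyloxy)phenyl]-5-oxo-10,11-dihydro-5H-dibenzo[a,d][7]annulene-10-carboxylic acid
Conditions: LiOH·H2O, THF/MeOH/H2O, 50 °C; aq. HCl
Reagents that add atoms: lithium hydroxide, [Li+].[OH-]
Why: Saponification of the methyl ester; the diaryl ketone has no α-hydrogen, and epimerisation at C10 is of no consequence because C10 becomes a radical in step 11.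

Step 9
Reactants: 15 (10R,11S)-1,3,6,8-tetrakis(benzyloxy)-11-[4-(benzyloxy)phenyl]-5-oxo-10,11-dihydro-5H-dibenzo[a,d][7]annulene-10-carboxylic acid
Product: 16 1,3-dioxoisoindolin-2-yl (10R,11S)-1,3,6,8-tetrakis(benzyloxy)-11-[4-(benzyloxy)phenyl]-5-oxo-10,11-dihydro-5H-dibenzo[a,d][7]annulene-10-carboxylate
Conditions: N-hydroxyphthalimide, N,N′-diisopropylcarbodiimide, DMAP (cat.), CH2Cl2, rt
Reagents that add atoms: N-hydroxyphthalimide, O=C1c2ccccc2C(=O)N1O
Why: Carbodiimide esterification gives the redox-active ester needed for single-electron decarboxylation.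

Step 10
Reactants: 17 2-bromo-4-chlorophenol
Product: 18 1-(benzyloxy)-2-bromo-4-chlorobenzene
Conditions: BnBr, K2CO3, DMF, rt
Reagents that add atoms: benzyl bromide, BrCc1ccccc1
Why: Williamson etherification of the phenol.

Step 11
Reactants: 16 1,3-dioxoisoindolin-2-yl ester of acid 15; 18 1-(benzyloxy)-2-bromo-4-chlorobenzene
Product: 21 (10R,11S)-1,3,6,8-tetrakis(benzyloxy)-10-[2-(benzyloxy)-5-chlorophenyl]-11-[4-(benzyloxy)phenyl]-10,11-dihydro-5H-dibenzo[a,d][7]annulen-5-one, via aryllithium 19 (not isolated), via arylzinc chloride 20 (not isolated)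
Conditions: 18, n-BuLi, THF, −78 °C; ZnCl2, → rt (3 equiv of 20); then 16, NiCl2·glyme (20 mol %), 4,4′-di-tert-butyl-2,2′-bipyridine (40 mol %), THF/DMF, rt
Reagents that add atoms: none
Why: Nickel-catalysed decarboxylative Negishi-type arylation in which single-electron reduction of the phthalimide ester releases CO2 and the benzylic C10 radical, which is captured by the aryl–nickel species from 20 and reductively eliminates; the aryl should enter anti to the pseudo-axial C11 aryl group to give mainly the trans (10R) isomer (any cis isomer is 23 itself), and the aryl chloride and the diaryl ketone are inert to the zinc reagent.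

Step 12
Reactants: 21 (10R,11S)-10-aryl ketone (trans)
Product: 23 (10S,11S)-1,3,6,8-tetrakis(benzyloxy)-10-[2-(benzyloxy)-5-chlorophenyl]-11-[4-(benzyloxy)phenyl]-10,11-dihydro-5H-dibenzo[a,d][7]annulen-5-one, via lithium dienolate 22 (not isolated)
Conditions: lithium 2,2,6,6-tetramethylpiperidide (1.5 equiv), THF, −78 → −40 °C; then AcOH (5 equiv) in THF, −78 °C
Reagents that add atoms: none
Why: Proposed new method: the non-enolisable diaryl ketone acidifies the ortho benzylic C10–H, so the hindered lithium amide should effect lateral deprotonation to the extended (o-quinodimethane) enolate 22 with planar C10, while C11–H is spared because a planar C11 anion would force its aryl group into the plane of ring A against the C1 benzyloxy group (allylic 1,3-strain); irreversible protonation at low temperature should then deliver hydrogen to C10 from the face opposite the pseudo-axial C11 aryl group and so leave ring C cis to it (10S), the closest known reaction types being lateral metalation of o-alkyl benzophenones and contra-thermodynamic epimerisation by kinetic protonation of enolates.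

Step 13
Reactants: 23 (10S,11S)-10-aryl ketone (cis)
Product: 24 (10S,11S)-1,3,8-tris(benzyloxy)-10-[2-(benzyloxy)-5-chlorophenyl]-11-[4-(benzyloxy)phenyl]-6-hydroxy-10,11-dihydro-5H-dibenzo[a,d][7]annulen-5-one
Conditions: MgBr2·OEt2 (3 equiv), toluene/Et2O, 60 °C; dil. HCl
Reagents that add atoms: none
Why: Chelation of magnesium between the C5 carbonyl and the C6 ether oxygen activates only this benzyl ether toward bromide attack, so the other five benzyl ethers should remain.

Step 14
Reactants: 24 6-hydroxy ketone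
Product: 25 (10S,11S)-1,3,8-tris(benzyloxy)-10-[2-(benzyloxy)-5-chlorophenyl]-11-[4-(benzyloxy)phenyl]-10,11-dihydro-5H-dibenzo[a,d][7]annulene-5,6-diol (C5 epimers)
Conditions: NaBH4, THF/MeOH, 0 °C → rt
Reagents that add atoms: none
Why: Hydride reduction of the o-hydroxy diaryl ketone to the benzhydrol; the configuration of C5 is irrelevant because C5 becomes planar in step 17.

Step 15
Reactants: 25 C5 carbinol
Product: 26 (10S,11S)-1,3,8-tris(benzyloxy)-10-[2-(benzyloxy)-5-chlorophenyl]-11-[4-(benzyloxy)phenyl]-5-(4-methylbenzenesulfonyl)-10,11-dihydro-5H-dibenzo[a,d][7]annulen-6-ol (C5 epimers)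
Conditions: p-TolSO2H (3 equiv), CH2Cl2, rt
Reagents that add atoms: p-toluenesulfinic acid, Cc1ccc(cc1)S(=O)O
Why: Acid-mediated SN1 substitution in which the C5 carbinol ionises readily (the cation is the protonated o-quinone methide, stabilised by the ortho hydroxy and para benzyloxy groups of ring B) and is trapped at sulfur by the sulfinate, giving a sulfone that releases the o-quinone methide under mild base.

Step 16
Reactants: 27 [4-(benzyloxy)phenyl]methanol
Product: 28 1-[4-(benzyloxy)benzyl]thiolan-1-ium tetrafluoroborate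
Conditions: tetrahydrothiophene (3 equiv), HBF4·OEt2, CH2Cl2, 0 °C → rt
Reagents that add atoms: tetrahydrothiophene, C1CCSC1; tetrafluoroboric acid, [H+].F[B-](F)(F)F
Why: SN1 alkylation of the sulfide by the acid-ionised electron-rich benzylic alcohol gives the sulfonium salt.

Step 17
Reactants: 26 C5 sulfone; 28 1-[4-(benzyloxy)benzyl]thiolan-1-ium tetrafluoroborate
Product: 31 (5S,10S,11S,12S)-configured left-half aryl chloride in which O–C12H[4-(benzyloxy)phenyl] bridges C6 and C5 of the 1,3,8-tris(benzyloxy)-10-[2-(benzyloxy)-5-chlorophenyl]-11-[4-(benzyloxy)phenyl]-10,11-dihydro-5H-dibenzo[a,d][7]annulene core as a trans-2,3-dihydrofuran, via o-quinone methide 29 (not isolated), via sulfonium ylide 30 (not isolated)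
Conditions: Cs2CO3 (3 equiv), CH2Cl2, 0 °C → rt
Reagents that add atoms: none
Why: o-Quinone methide [4+1] annulation with a sulfur ylide, in which carbonate eliminates sulfinate from 26 to give 29 and deprotonates 28 to ylide 30, the ylide adds to C5 from the face opposite the two cis aryl groups at C10 and C11 (setting C5 as S with H5 syn to those aryls), and the phenoxide then displaces tetrahydrothiophene in a 5-exo-tet closure through the less crowded betaine conformer to give the trans-dihydrofuran (C12 S).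

Step 18
Reactants: 32 1,3-bis(benzyloxy)-5-bromobenzene
Product: 33 2,4-bis(benzyloxy)-6-bromobenzaldehyde
Conditions: POCl3, DMF, 0 → 70 °C; H2O
Reagents that add atoms: N,N-dimethylformamide, CN(C)C=O; water, O
Why: Vilsmeier–Haack formylation should occur para to one benzyloxy group and ortho to the other (C2), the position between the two ethers being more hindered.

Step 19
Reactants: 33 2,4-bis(benzyloxy)-6-bromobenzaldehyde
Product: 34 4-(benzyloxy)-2-bromo-6-hydroxybenzaldehyde
Conditions: MgBr2·OEt2 (1.5 equiv), toluene/Et2O, 60 °C; dil. HCl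
Reagents that add atoms: none
Why: Magnesium chelation between the aldehyde and the ortho ether oxygen directs bromide to that benzyl group only.

Step 20
Reactants: 32 1,3-bis(benzyloxy)-5-bromobenzene; 34 4-(benzyloxy)-2-bromo-6-hydroxybenzaldehyde
Product: 36 5-(benzyloxy)-2-{[3,5-bis(benzyloxy)phenyl](hydroxy)methyl}-3-bromophenol (racemic), via Grignard reagent 35 (not isolated)
Conditions: 32, Mg, THF, 40 °C (2.3 equiv of 35); 34, THF, 0 °C → rt; aq. NH4Cl
Reagents that add atoms: none
Why: Grignard addition to the aldehyde after the first equivalent has deprotonated the phenol; bromine–magnesium exchange on the aryl bromide of 34 is slow at this temperature.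

Step 21
Reactants: 36 o-hydroxybenzhydrol
Product: 37 5-(benzyloxy)-2-{[3,5-bis(benzyloxy)phenyl](4-methylbenzenesulfonyl)methyl}-3-bromophenol (racemic)
Conditions: p-TolSO2H (3 equiv), CH2Cl2, rt
Reagents that add atoms: p-toluenesulfinic acid, Cc1ccc(cc1)S(=O)O
Why: The same SN1 sulfinate substitution of an o-hydroxybenzhydrol as in step 15.

Step 22
Reactants: 27 [4-(benzyloxy)phenyl]methanol
Product: 38 (1R,4R,5R)-6-[4-(benzyloxy)benzyl]-4,7,7-trimethyl-6-thiabicyclo[3.2.1]octan-6-ium tetrafluoroborate
Conditions: (1R,4R,5R)-isothiocineole (1.0 equiv), HBF4·OEt2, CH2Cl2, 0 °C → rt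
Reagents that add atoms: (1R,4R,5R)-isothiocineole, C[C@@H]1CC[C@@H]2C[C@H]1SC2(C)C; tetrafluoroboric acid, [H+].F[B-](F)(F)F
Why: SN1 alkylation as in step 16, which should occur on the less hindered sulfur lone pair of the bicyclic sulfide and give one sulfonium diastereomer.

Step 23
Reactants: 37 sulfone; 38 chiral sulfonium tetrafluoroborate
Product: 41 (2S,3S)-6-(benzyloxy)-2-[4-(benzyloxy)phenyl]-3-[3,5-bis(benzyloxy)phenyl]-4-bromo-2,3-dihydro-1-benzofuran, via o-quinone methide 39 (not isolated), via chiral sulfonium ylide 40 (not isolated)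
Conditions: Cs2CO3 (3 equiv), CH2Cl2, −20 °C → rt
Reagents that add atoms: none
Why: Proposed new method: carbonate generates o-quinone methide 39 and the chiral benzylic ylide 40, whose rigid sulfide scaffold fixes the ylide conformation and shields one face of the ylide carbon, so that conjugate addition to the methide carbon through the favoured betaine followed by invertive 5-exo-tet displacement of the sulfide by the phenoxide should give the trans product with C2 and C3 both S; the closest known reaction types are the racemic [4+1] annulation of o-quinone methides with sulfur ylides and the asymmetric epoxidation of aldehydes and cyclopropanation of enones with chiral benzylsulfonium ylides of this class.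

Step 24
Reactants: 41 (2S,3S)-4-bromo-dihydrobenzofuran
Product: 42 (2S,3S)-6-(benzyloxy)-2-[4-(benzyloxy)phenyl]-3-[3,5-bis(benzyloxy)phenyl]-4-ethenyl-2,3-dihydro-1-benzofuran
Conditions: CH2=CHSnBu3, Pd(PPh3)4 (5 mol %), toluene, 100 °C
Reagents that add atoms: tributyl(vinyl)stannane, C=C[Sn](CCCC)(CCCC)CCCC
Why: Stille coupling of the aryl bromide at zerovalent palladium installs the vinyl group without touching the benzyl ethers or the stereocentres.

Step 25
Reactants: 31 left-half aryl chloride; 42 right-half vinyl-dihydrobenzofuran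
Product: 43 deca-O-benzyl ether of the target (E-stilbene)
Conditions: Pd2(dba)3 (3 mol %), P(t-Bu)3 (12 mol %), Cy2NMe, 1,4-dioxane, 100 °C
Reagents that add atoms: none
Why: Mizoroki–Heck reaction in which the electron-rich aryl chloride adds oxidatively to zerovalent palladium bearing the bulky electron-rich phosphine, migratory insertion places the aryl on the terminal alkene carbon, and syn β-hydride elimination gives the E-stilbene.

Step 26
Reactants: 43 deca-O-benzyl ether of the target
Product: 44 target CNP0266373.2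
Conditions: BCl3 (excess), pentamethylbenzene (excess), CH2Cl2, −78 °C; MeOH quench
Reagents that add atoms: none
Why: BCl3 cleaves the ten aryl benzyl ethers at low temperature while pentamethylbenzene scavenges the benzyl cations, conditions that should spare the stilbene, the two trans-dihydrofurans and the acid-labile C11 centre.

**Compound list**
1 | methyl 3,5-bis(benzyloxy)benzoate | COC(=O)c1cc(OCc2ccccc2)cc(OCc2ccccc2)c1 | starting material
2 | methyl 3-[3,5-bis(benzyloxy)phenyl]-3-oxopropanoate | COC(=O)CC(=O)c1cc(OCc2ccccc2)cc(OCc2ccccc2)c1 | intermediate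
3 | 4-(benzyloxy)benzaldehyde | O=Cc1ccc(OCc2ccccc2)cc1 | starting material
4 | methyl 2-[3,5-bis(benzyloxy)benzoyl]-3-[4-(benzyloxy)phenyl]prop-2-enoate (E/Z mixture) | COC(=O)C(=Cc1ccc(OCc2ccccc2)cc1)C(=O)c1cc(OCc2ccccc2)cc(OCc2ccccc2)c1 | intermediate
5 | methyl (2R,3S)-4,6-bis(benzyloxy)-3-[4-(benzyloxy)phenyl]-1-oxo-2,3-dihydro-1H-indene-2-carboxylate | COC(=O)[C@H]1C(=O)c2cc(OCc3ccccc3)cc(OCc3ccccc3)c2[C@@H]1c1ccc(OCc2ccccc2)cc1 | intermediate
6 | 3,5-bis(benzyloxy)phenol | Oc1cc(OCc2ccccc2)cc(OCc2ccccc2)c1 | starting material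
7 | 3,5-bis(benzyloxy)-2-bromophenol | Oc1cc(OCc2ccccc2)cc(OCc2ccccc2)c1Br | intermediate
8 | [3,5-bis(benzyloxy)-2-bromophenoxy]trimethylsilane | C[Si](C)(C)Oc1cc(OCc2ccccc2)cc(OCc2ccccc2)c1Br | intermediate
9 | {2,4-bis(benzyloxy)-6-[(trimethylsilyl)oxy]phenyl}lithium | [Li]c1c(OCc2ccccc2)cc(OCc2ccccc2)cc1O[Si](C)(C)C | intermediate
10 | lithium 3,5-bis(benzyloxy)-2-(trimethylsilyl)phenolate | [Li+].[O-]c1cc(OCc2ccccc2)cc(OCc2ccccc2)c1[Si](C)(C)C | intermediate
11 | 3,5-bis(benzyloxy)-2-(trimethylsilyl)phenyl trifluoromethanesulfonate | C[Si](C)(C)c1c(OCc2ccccc2)cc(OCc2ccccc2)cc1OS(=O)(=O)C(F)(F)F | intermediate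
12 | 3,5-bis(benzyloxy)benzyne (triple bond between the former C–OTf and C–SiMe3 carbons) | C1#CC(OCc2ccccc2)=CC(OCc2ccccc2)=C1 | intermediate
13 | cesium benzocyclobutenoxide from addition of the enolate of 5 to 12 and closure onto the ketone (C3 as in 5; cis ring-fusion carbons not drawn) | [Cs+].COC(=O)C12[C@@H](c3ccc(OCc4ccccc4)cc3)c3c(OCc4ccccc4)cc(OCc4ccccc4)cc3C1([O-])c1c(OCc3ccccc3)cc(OCc3ccccc3)cc12 | intermediate
14 | methyl (10R,11S)-1,3,6,8-tetrakis(benzyloxy)-11-[4-(benzyloxy)phenyl]-5-oxo-10,11-dihydro-5H-dibenzo[a,d][7]annulene-10-carboxylate | COC(=O)[C@H]1c2cc(OCc3ccccc3)cc(OCc3ccccc3)c2C(=O)c2cc(OCc3ccccc3)cc(OCc3ccccc3)c2[C@@H]1c1ccc(OCc2ccccc2)cc1 | intermediate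
15 | (10R,11S)-1,3,6,8-tetrakis(benzyloxy)-11-[4-(benzyloxy)phenyl]-5-oxo-10,11-dihydro-5H-dibenzo[a,d][7]annulene-10-carboxylic acid | OC(=O)[C@H]1c2cc(OCc3ccccc3)cc(OCc3ccccc3)c2C(=O)c2cc(OCc3ccccc3)cc(OCc3ccccc3)c2[C@@H]1c1ccc(OCc2ccccc2)cc1 | intermediate
16 | 1,3-dioxoisoindolin-2-yl ester of 15 | O=C(ON1C(=O)c2ccccc2C1=O)[C@H]1c2cc(OCc3ccccc3)cc(OCc3ccccc3)c2C(=O)c2cc(OCc3ccccc3)cc(OCc3ccccc3)c2[C@@H]1c1ccc(OCc2ccccc2)cc1 | intermediate
17 | 2-bromo-4-chlorophenol | Oc1ccc(Cl)cc1Br | starting material
18 | 1-(benzyloxy)-2-bromo-4-chlorobenzene | Clc1ccc(OCc2ccccc2)c(Br)c1 | intermediate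
19 | [2-(benzyloxy)-5-chlorophenyl]lithium | [Li]c1cc(Cl)ccc1OCc1ccccc1 | intermediate
20 | [2-(benzyloxy)-5-chlorophenyl]zinc chloride | Cl[Zn]c1cc(Cl)ccc1OCc1ccccc1 | intermediate
21 | (10R,11S)-1,3,6,8-tetrakis(benzyloxy)-10-[2-(benzyloxy)-5-chlorophenyl]-11-[4-(benzyloxy)phenyl]-10,11-dihydro-5H-dibenzo[a,d][7]annulen-5-one (trans) | Clc1ccc(OCc2ccccc2)c(c1)[C@H]1c2cc(OCc3ccccc3)cc(OCc3ccccc3)c2C(=O)c2cc(OCc3ccccc3)cc(OCc3ccccc3)c2[C@@H]1c1ccc(OCc2ccccc2)cc1 | intermediate
22 | lithium dienolate of 21 (O–C5=C5a and C9a=C10; C11 retained) | [Li+].[O-]C1=C2C(OCc3ccccc3)=CC(OCc3ccccc3)=CC2=C(c2cc(Cl)ccc2OCc2ccccc2)[C@@H](c2ccc(OCc3ccccc3)cc2)c2c(OCc3ccccc3)cc(OCc3ccccc3)cc12 | intermediate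
23 | (10S,11S)-1,3,6,8-tetrakis(benzyloxy)-10-[2-(benzyloxy)-5-chlorophenyl]-11-[4-(benzyloxy)phenyl]-10,11-dihydro-5H-dibenzo[a,d][7]annulen-5-one (cis) | Clc1ccc(OCc2ccccc2)c(c1)[C@@H]1c2cc(OCc3ccccc3)cc(OCc3ccccc3)c2C(=O)c2cc(OCc3ccccc3)cc(OCc3ccccc3)c2[C@@H]1c1ccc(OCc2ccccc2)cc1 | intermediate
24 | (10S,11S)-1,3,8-tris(benzyloxy)-10-[2-(benzyloxy)-5-chlorophenyl]-11-[4-(benzyloxy)phenyl]-6-hydroxy-10,11-dihydro-5H-dibenzo[a,d][7]annulen-5-one | Clc1ccc(OCc2ccccc2)c(c1)[C@@H]1c2cc(OCc3ccccc3)cc(O)c2C(=O)c2cc(OCc3ccccc3)cc(OCc3ccccc3)c2[C@@H]1c1ccc(OCc2ccccc2)cc1 | intermediate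
25 | (10S,11S)-1,3,8-tris(benzyloxy)-10-[2-(benzyloxy)-5-chlorophenyl]-11-[4-(benzyloxy)phenyl]-10,11-dihydro-5H-dibenzo[a,d][7]annulene-5,6-diol (C5 epimers) | Clc1ccc(OCc2ccccc2)c(c1)[C@@H]1c2cc(OCc3ccccc3)cc(O)c2C(O)c2cc(OCc3ccccc3)cc(OCc3ccccc3)c2[C@@H]1c1ccc(OCc2ccccc2)cc1 | intermediate
26 | (10S,11S)-1,3,8-tris(benzyloxy)-10-[2-(benzyloxy)-5-chlorophenyl]-11-[4-(benzyloxy)phenyl]-5-(4-methylbenzenesulfonyl)-10,11-dihydro-5H-dibenzo[a,d][7]annulen-6-ol (C5 epimers) | Clc1ccc(OCc2ccccc2)c(c1)[C@@H]1c2cc(OCc3ccccc3)cc(O)c2C(S(=O)(=O)c2ccc(C)cc2)c2cc(OCc3ccccc3)cc(OCc3ccccc3)c2[C@@H]1c1ccc(OCc2ccccc2)cc1 | intermediate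
27 | [4-(benzyloxy)phenyl]methanol | OCc1ccc(OCc2ccccc2)cc1 | starting material
28 | 1-[4-(benzyloxy)benzyl]thiolan-1-ium tetrafluoroborate | F[B-](F)(F)F.C1CC[S+](C1)Cc1ccc(OCc2ccccc2)cc1 | intermediate
29 | (10S,11S) o-quinone methide from 26 (C5=C5a, C6=O) | Clc1ccc(OCc2ccccc2)c(c1)[C@@H]1C2=CC(OCc3ccccc3)=CC(=O)C2=Cc2cc(OCc3ccccc3)cc(OCc3ccccc3)c2[C@@H]1c1ccc(OCc2ccccc2)cc1 | intermediate
30 | [4-(benzyloxy)phenyl](thiolan-1-ium-1-yl)methanide | [CH-](c1ccc(OCc2ccccc2)cc1)[S+]1CCCC1 | intermediate
31 | left-half aryl chloride, (5S,10S,11S,12S): trans-dihydrofuran O–C12H[4-(benzyloxy)phenyl] fused at C5–C5a–C6 of the 1,3,8-tris(benzyloxy)-10-[2-(benzyloxy)-5-chlorophenyl]-11-[4-(benzyloxy)phenyl]-10,11-dihydro-5H-dibenzo[a,d][7]annulene core | O(Cc5ccccc5)c1ccc([C@H]2c3c(OCc5ccccc5)cc(OCc5ccccc5)cc3[C@H]3c4c(cc(OCc5ccccc5)cc4[C@H]2c2cc(Cl)ccc2OCc2ccccc2)O[C@@H]3c2ccc(OCc5ccccc5)cc2)cc1 | intermediate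
32 | 1,3-bis(benzyloxy)-5-bromobenzene | Brc1cc(OCc2ccccc2)cc(OCc2ccccc2)c1 | starting material
33 | 2,4-bis(benzyloxy)-6-bromobenzaldehyde | O=Cc1c(Br)cc(OCc2ccccc2)cc1OCc1ccccc1 | intermediate
34 | 4-(benzyloxy)-2-bromo-6-hydroxybenzaldehyde | O=Cc1c(O)cc(OCc2ccccc2)cc1Br | intermediate
35 | [3,5-bis(benzyloxy)phenyl]magnesium bromide | Br[Mg]c1cc(OCc2ccccc2)cc(OCc2ccccc2)c1 | intermediate
36 | 5-(benzyloxy)-2-{[3,5-bis(benzyloxy)phenyl](hydroxy)methyl}-3-bromophenol (racemic) | Oc1cc(OCc2ccccc2)cc(Br)c1C(O)c1cc(OCc2ccccc2)cc(OCc2ccccc2)c1 | intermediate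
37 | 5-(benzyloxy)-2-{[3,5-bis(benzyloxy)phenyl](4-methylbenzenesulfonyl)methyl}-3-bromophenol (racemic) | Oc1cc(OCc2ccccc2)cc(Br)c1C(c1cc(OCc2ccccc2)cc(OCc2ccccc2)c1)S(=O)(=O)c1ccc(C)cc1 | intermediate
38 | (1R,4R,5R)-6-[4-(benzyloxy)benzyl]-4,7,7-trimethyl-6-thiabicyclo[3.2.1]octan-6-ium tetrafluoroborate (one diastereomer at sulfur, not drawn) | F[B-](F)(F)F.C[C@@H]1CC[C@@H]2C[C@H]1[S+](Cc1ccc(OCc3ccccc3)cc1)C2(C)C | intermediate
39 | 5-(benzyloxy)-3-bromo-6-[3,5-bis(benzyloxy)benzylidene]cyclohexa-2,4-dien-1-one (o-quinone methide from 37) | O=C1C=C(OCc2ccccc2)C=C(Br)C1=Cc1cc(OCc2ccccc2)cc(OCc2ccccc2)c1 | intermediate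
40 | ylide of 38: [4-(benzyloxy)phenyl][(1R,4R,5R)-4,7,7-trimethyl-6-thiabicyclo[3.2.1]octan-6-ium-6-yl]methanide | C[C@@H]1CC[C@@H]2C[C@H]1[S+]([CH-]c1ccc(OCc3ccccc3)cc1)C2(C)C | intermediate
41 | (2S,3S)-6-(benzyloxy)-2-[4-(benzyloxy)phenyl]-3-[3,5-bis(benzyloxy)phenyl]-4-bromo-2,3-dihydro-1-benzofuran | Brc1cc(OCc3ccccc3)cc2c1[C@H](c1cc(OCc3ccccc3)cc(OCc3ccccc3)c1)[C@@H](c1ccc(OCc3ccccc3)cc1)O2 | intermediate
42 | (2S,3S)-6-(benzyloxy)-2-[4-(benzyloxy)phenyl]-3-[3,5-bis(benzyloxy)phenyl]-4-ethenyl-2,3-dihydro-1-benzofuran | C=Cc1cc(OCc3ccccc3)cc2c1[C@H](c1cc(OCc3ccccc3)cc(OCc3ccccc3)c1)[C@@H](c1ccc(OCc3ccccc3)cc1)O2 | intermediate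
43 | deca-O-benzyl ether of the target (left half 5S,10S,11S,12S; right half 2S,3S; E-alkene) | O(Cc5ccccc5)c1ccc([C@H]2c3c(OCc5ccccc5)cc(OCc5ccccc5)cc3[C@H]3c4c(cc(OCc5ccccc5)cc4[C@H]2c2cc(/C=C/c4cc(OCc5ccccc5)cc5c4[C@H](c4cc(OCc6ccccc6)cc(OCc6ccccc6)c4)[C@@H](c4ccc(OCc6ccccc6)cc4)O5)ccc2OCc2ccccc2)O[C@@H]3c2ccc(OCc5ccccc5)cc2)cc1 | intermediate
44 | CNP0266373.2 (left half 5S,10S,11S,12S; right half 2S,3S; E-alkene) | Oc1ccc([C@H]2c3c(O)cc(O)cc3[C@H]3c4c(cc(O)cc4[C@H]2c2cc(/C=C/c4cc(O)cc5c4[C@H](c4cc(O)cc(O)c4)[C@@H](c4ccc(O)cc4)O5)ccc2O)O[C@@H]3c2ccc(O)cc2)cc1 | target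

**Step count and risks**

Total step count: 26. Longest linear sequence: 14 steps (steps 1–3, 7–9, 11–15, 17, 25, 26).

Three steps most likely to fail:

Step 12 (bears the label). The proton transfer to C10 may lose facial selectivity, for example by proton return through the O-protonated dienol or by equilibration back toward the trans isomer. The fallback uses known chemistry and sets out from 21. The same lateral enolate 22 is trapped at C10 with PhSeCl (enolate selenenylation) to give the C10 phenyl selenide F1. Bu3SnH and AIBN in toluene at 80 °C then cleave the C–Se bond, and the planar diarylmethyl radical at C10 takes hydrogen from the tin hydride on the face away from the C11 aryl group. This changes the stereo-determining event from a proton transfer to a hydrogen-atom transfer and comes back to the route at 23.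

Step 23 (bears the label). The chiral benzylic ylide may add to the hindered, bromine-flanked o-quinone methide with low facial discrimination, or the electron-rich sulfonium salt may ionise before the ylide forms. The fallback uses known chemistry and sets out from 37. It is annulated with the achiral salt 28 under the conditions of step 17, which gives the racemic trans bromide, that is 41 together with the (2R,3R)-enantiomer of 41 F2. The two are separated by preparative HPLC on a chiral stationary phase, and the route is rejoined at 41.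

Step 11. The hindered benzylic C10 radical may dimerise or be reduced faster than it is captured by the nickel species carrying the ortho-substituted aryl group. The fallback sets out from acid 15 and aryl bromide 18 and changes both the radical source and the role of the aryl partner. The free carboxylate is oxidised by a photoexcited iridium catalyst (Ir[dF(CF3)ppy]2(dtbbpy)PF6, blue light) while NiCl2·glyme with 4,4′-di-tert-butyl-2,2′-bipyridine and Cs2CO3 in DMF takes up the aryl bromide by oxidative addition, so that no activated ester and no organozinc reagent are needed. It comes back to the route at 21 and makes no new compound.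

**Further compounds**
F1 | step 12 | (11S)-1,3,6,8-tetrakis(benzyloxy)-10-[2-(benzyloxy)-5-chlorophenyl]-11-[4-(benzyloxy)phenyl]-10-(phenylselanyl)-10,11-dihydro-5H-dibenzo[a,d][7]annulen-5-one (either C10 epimer) | Clc1ccc(OCc2ccccc2)c(c1)C1([Se]c2ccccc2)c2cc(OCc3ccccc3)cc(OCc3ccccc3)c2C(=O)c2cc(OCc3ccccc3)cc(OCc3ccccc3)c2[C@@H]1c1ccc(OCc2ccccc2)cc1
F2 | step 23 | (2R,3R)-6-(benzyloxy)-2-[4-(benzyloxy)phenyl]-3-[3,5-bis(benzyloxy)phenyl]-4-bromo-2,3-dihydro-1-benzofuran | Brc1cc(OCc3ccccc3)cc2c1[C@@H](c1cc(OCc3ccccc3)cc(OCc3ccccc3)c1)[C@H](c1ccc(OCc3ccccc3)cc1)O2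
F0 | step 11 | none | none
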